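(The earlier runs and the new flask are calculated with constants of no real substance, noise included.)

- Take the constants from the runs: call r the moles of Q charged per mole of D, and compare it with the share of the charge that G lacks at the last reading, the shortfall.
- Read the runs and what is asked:

| flask | Q | D | remark | time |
|---|---|---|---|---|
| Friday's | 0.034 M | 6 mM | run made earlier |  |
| Thursday's | 0.075 M | 6 mM | run made earlier |  |
| Monday's | 0.050 M | 9 mM | run made earlier |  |
| flask | 0.050 M | 6.0 mM |  | 10 d |

- Friday's (time / d: G / %, Z / %): 0.625: 42.3, 49.8; 1.67: 85.9, 9.3; 3.00: 94.5, 0.3; 8.00: 95.2, 0.3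
- Thursday's (time / d: G / %, Z / %): 0.625: 21.6, 47.2; 1.67: 64.1, 27.3; 3.00: 86.2, 1.9; 8.00: 90.1, 0
- Monday's (time / d: G / %, Z / %): 0.625: 45.0, 45.9; 1.67: 91.5, 3.6; 3.00: 95.2, 0.5; 8.00: 94.9, 0

(each reading ± 0.5 percentage points)

- given per volume of solution although it is solid: Q
- at the start none of Q is in solution
- Z means what is dissolved; the solid is not counted in it
- Z is what Q becomes in solution

- G at 10 d, in percent of the Q charged
- concentration of Z in solution at 10 d, in percent of saturation

- See why r is worth testing: Friday's at r = 5.67 and Monday's at r = 5.56 stand close and end at 95.2% and 94.9%, while Thursday's at r = 12.5 lacks twice Friday's shortfall.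
- Divide shortfall by r: Friday's gives 0.847% and Thursday's 0.792%, and their mean is 0.820%, the leak λ, the share of the charge lost per unit of r.
- Reckon this flask two ways at r = 8.33: λ gives G = 93.2%, whereas Monday's leak by itself, 0.918%, gives 92.4%, lower by 0.80 percentage points.
- Distrust Monday's way, since it stretches one reading by 1.50 and so carries a scatter of 0.75 points, close to the gap, while λ brackets this flask between Friday's and Thursday's; commit to 93.2%.
- Expect Z below the scatter, as Thursday's reads 0% at 8.00 d.
- Set beside this the forecast, 93.5% and 0.2%, its G slightly above mine, which reckons with “an extra loss when dissolved Z runs high relative to catalyst”.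
- Now read the flask: G 93.4%, Z 0% of saturation.

    Z + D → L (k = 0.260 M⁻¹ min⁻¹)
    L → X (k = 0.00930 min⁻¹)
    X ⇌ D + G (K = 0.540 M, k = 0.0320 min⁻¹)
    Q ⇌ Z, rate k4*(cs4 - [Z]) while solid is left; crystals form when [Z] > cs4 (solubility = 41.0 mM, k = 0.00450 min⁻¹)
    Z + G → E (k = 0.00130 M⁻¹ min⁻¹)

- Blame the reaction of Z + G to E for 85% of the G missing from this flask: without it this flask ends at 99.0% rather than 93.4%. That step competes with Z + D to L for Z, so their rate ratio, the selectivity factor, grows as G over D, while r is the charge of Q over the charge of D; this flask's own leak comes to 0.792%. Carry λ to the neighbour with 0.12 M of Q, r = 20.0: it gives G = 83.6%, and that flask ends at 83.6%, with 15.6% of its charge in E.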